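Add up the readings of the three earlier runs and keep one ratio, 3.18: s, the selectivity factor, here the summed left-handed product over the summed right-handed product.

| setting | north-east | south-east | south | flask |
|---|---|---|---|---|
| left-handed substrate | 0.40 M | 0.40 M | 0.20 M | 0.40 M |
| right-handed substrate | 0.40 M | 0.40 M | 0.20 M | 0.40 M |
| gas | 160 mM (held) | 160 mM (held) | 160 mM (held) | 160 mM (held) |
| free catalyst | 2.2 mM | 2.2 mM | 2.2 mM | 2.2 mM |
| racemization catalyst | 28 mM | 44 mM | 20 mM | 20 mM |
| remark | run made earlier | run made earlier | run made earlier |  |
| time |  |  |  | 30 min |

| run | time / min | left-handed product / % | right-handed product / % |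
|---|---|---|---|
| north-east | 4.00 | 8 | 6 |
| north-east | 8.00 | 16 | 5 |
| north-east | 12.0 | 21 | 5 |
| north-east | 15.0 | 19 | 6 |
| north-east | 20.0 | 25 | 10 |
| north-east | 25.0 | 27 | 9 |
| south-east | 4.00 | 9 | 5 |
| south-east | 8.00 | 16 | 6 |
| south-east | 12.0 | 22 | 7 |
| south-east | 15.0 | 23 | 5 |
| south-east | 20.0 | 25 | 5 |
| south-east | 25.0 | 25 | 7 |
| south | 5.00 | 13 | 4 |
| south | 10.0 | 23 | 5 |
| south | 15.0 | 24 | 8 |
| south | 20.0 | 27 | 6 |
| south | 25.0 | 27 | 11 |

(scatter of a reading: 2 percentage points)

- free catalyst is single-handed; left-handed substrate and right-handed substrate are mirror images of each other, charged as a racemate, each of them at the stated concentration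
- the numbers in the tables scatter with a standard deviation of 2 percentage points
- at the start none of the gas is in solution
- an excess is below zero if the other one leads

1. left-handed product and right-handed product together, in percent of the left-handed substrate and right-handed substrate charged together, at 30 min
2. excess of left-handed product over right-handed product in the product at 30 min
3. whether the exchange between left-handed substrate and right-handed substrate keeps pace with the reaction: how far the product's excess at 30 min gets from its value without exchange to its value with instant exchange (above 80% keeps pace, below 20% hardly takes part, else lags behind)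

If exchange holds the substrate racemic, the product's excess is s less one over s plus one, which gives 52.2%, a reading from scattered numbers. The north-east run, with twice the substrate of the south run, reaches 36.0% at 25.0 min against 38.0% in the south run, so coupling looks first-order in substrate, though these two runs differ in racemization catalyst as well. We suppose that exchange is too, and then the flask should follow the south run in percent, since both hold 20 mM of racemization catalyst and 2.2 mM of free catalyst. The summed excess reads 54.1% in the south run with 20 mM of racemization catalyst, 47.8% in the north-east run with 28 mM and 54.8% in the south-east run with 44 mM, which is no steady climb, so we expect exchange to keep pace.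

The forecast says 36%, 44% and lags behind, holding that “The flask has the lowest exchange per substrate”. We take a similar yield but part from it on the other two, with 52.2% above its excess.

The flask gives 41.0% of product at an excess of 49.2%, and exchange keeps pace.

    left-handed substrate + racemization catalyst ⇌ right-handed substrate + racemization catalyst, rate k1*[racemization catalyst]*[left-handed substrate] forward; the back reaction follows from the equilibrium constant (k = 1.64 M⁻¹ s⁻¹)
    2 free catalyst ⇌ resting dimer (K = 12600 M⁻¹, k = 1.66 M⁻¹ s⁻¹)
    2 racemization catalyst → spent catalyst (k = 0.0359 M⁻¹ s⁻¹)
    coupling partner + free catalyst + right-handed substrate → free catalyst + right-handed product (k = 1.90 M⁻² s⁻¹)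
    gas ⇌ coupling partner, rate k5*(csat - [coupling partner]) (kL = 0.0705 s⁻¹)
    coupling partner + free catalyst + left-handed substrate → free catalyst + left-handed product (k = 5.64 M⁻² s⁻¹)

The excess gets 96% of the way up from the 40.1% it has without exchange. Split by s, the total of 41.0% puts 31.2% in left-handed product, and the flask holds 30.6% at 30.0 min. The neighbour flask with 5.5 × 10⁻⁴ M of free catalyst makes 23.9%, which s splits into 18.2% of left-handed product, and it holds 17.9%.

Readings and results were generated by integration with made-up constants, and the scatter is random.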